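**Retrosynthetic overview**
1. Last operations: acylate the C8 hydroxyl with (2Z)-4-acetoxy-3-methylbut-2-enoic acid, then free the C15 hydroxyl from its silyl ether.
2. Key disconnection C6–C7: the α-methylene-γ-lactone (O, C6, C7, C11, C12, exocyclic C13) is fused to the ten-membered carbocycle (C1–C10) at C6–C7, so C13–C11(CO2Me)=C7 is a 2-carboxyallyl unit and C6 a carbinol carbon. A chromium-mediated intramolecular allylation of a C6 dienal by a C13 allylic bromide therefore closes the carbocycle with one C–C bond and lets O6 close the lactone.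
3. The open-chain precursor comes from a C3–C4 Sonogashira union of an epoxy alkyne with a (Z)-vinyl iodide, followed by Lindlar reduction to the Z C2=C3 bond. Both trisubstituted olefin units derive from but-2-yne-1,4-diol by trans-hydroalumination/iodination.
4. Stereocentres: C8 by asymmetric vinylogous Mukaiyama aldol, C1/C10 by Sharpless epoxidation, C6/C7 in the key step under control of C8.
5. Ring order: oxirane (step 10), then ten-membered carbocycle and γ-lactone together (step 20).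

Key step: step 20

Remark on the chemistry: germacrane numbering is used for locants (ring C1–C10, lactone carbons C11–C13, methyl C14, hydroxymethyl C15). It is assumed that the allylchromium reagent formed from bromide 26 is captured by the aldehyde before it loses the double-bond geometry of the bromide (C8 cis to the ester).

Abbreviations: PMB = 4-methoxybenzyl, TES = triethylsilyl, TBS = tert-butyldimethylsilyl, TBDPS = tert-butyldiphenylsilyl.

**Route**

Step 1
Reactants: 1 but-2-yne-1,4-diol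
Product: 2 4-[(4-methoxybenzyl)oxy]but-2-yn-1-ol
Conditions: NaH (1.0 equiv), 4-methoxybenzyl chloride (1.0 equiv), Bu4NI (cat.), THF/DMF, 0 °C to rt, diol in threefold excess
Reagents that add atoms: 4-methoxybenzyl chloride, COc1ccc(CCl)cc1
Why: Williamson ether synthesis on an excess of the symmetrical diol should give the mono-ether statistically; no stereocentre is involved.

Step 2
Reactants: 2 4-[(4-methoxybenzyl)oxy]but-2-yn-1-ol
Product: 3 4-[(4-methoxybenzyl)oxy]but-2-ynal
Conditions: MnO2 (activated, excess), CH2Cl2, rt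
Reagents that add atoms: none
Why: MnO2 oxidation of a propargylic alcohol should stop cleanly at the ynal.

Step 3
Reactants: 4 methyl 3-methylbut-2-enoate
Product: 6 tert-butyl{[(1Z)-1-methoxy-3-methylbuta-1,3-dien-1-yl]oxy}dimethylsilane, via lithium dienolate 5 (not isolated)
Conditions: LiN(iPr)2, THF/DMPU, −78 °C; then TBSCl, −78 °C to rt
Reagents that add atoms: tert-butylchlorodimethylsilane, CC(C)(C)[Si](C)(C)Cl
Why: γ-deprotonation of the senecioate gives the extended enolate, and O-silylation (silyl ketene acetal formation) gives the silyl dienol ether, whose ketene-acetal geometry is immaterial for the next step.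

Step 4
Reactants: 3 4-[(4-methoxybenzyl)oxy]but-2-ynal; 6 tert-butyl{[(1Z)-1-methoxy-3-methylbuta-1,3-dien-1-yl]oxy}dimethylsilane
Product: 8 methyl (2E,5R)-5-hydroxy-8-[(4-methoxybenzyl)oxy]-3-methyloct-2-en-6-ynoate, via trichlorosilyl aldolate 7 (not isolated)
Conditions: SiCl4 (1.1 equiv), chiral binaphthyldiamine-derived bisphosphoramide (5 mol %, enantiomer chosen for Re-face attack), iPr2NEt (0.2 equiv), CH2Cl2, −78 °C; aqueous work-up
Reagents that add atoms: none
Why: Catalytic asymmetric vinylogous Mukaiyama aldol (Lewis-base-activated SiCl4): γ-attack through the s-trans dienolate should give the 2E enoate, and the chiral phosphoramide-bound silicon cation should direct Re-face addition to the ynal, setting C8 (carbinol, R).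

Step 5
Reactants: 8 methyl (2E,5R)-5-hydroxy-8-[(4-methoxybenzyl)oxy]-3-methyloct-2-en-6-ynoate
Product: 9 (2E,5R)-8-[(4-methoxybenzyl)oxy]-3-methyloct-2-en-6-yne-1,5-diol
Conditions: iBu2AlH (3.2 equiv), CH2Cl2, −78 °C
Reagents that add atoms: none
Why: iBu2AlH 1,2-reduction of the enoate should give the allylic alcohol without touching the alkyne or the stereocentre.

Step 6
Reactants: 9 (2E,5R)-8-[(4-methoxybenzyl)oxy]-3-methyloct-2-en-6-yne-1,5-diol
Product: 11 (2E,5R,6Z)-7-iodo-8-[(4-methoxybenzyl)oxy]-3-methylocta-2,6-diene-1,5-diol, via cyclic alkenylalane 10 (not isolated)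
Conditions: NaAlH2(OCH2CH2OMe)2 (Red-Al, 3.5 equiv), THF, 0 °C to rt; then I2, THF, −78 to 0 °C
Reagents that add atoms: iodine, II
Why: Hydroxyl-directed trans-hydroalumination of the propargylic alcohol places H on C7 and Al on the distal carbon C11, and iodinolysis with retention should give the Z vinyl iodide (C8 cis to iodine, trans to C13).

Step 7
Reactants: 11 (2E,5R,6Z)-7-iodo-8-[(4-methoxybenzyl)oxy]-3-methylocta-2,6-diene-1,5-diol
Product: 12 1,5-bis(triethylsilyl) ether of diol 11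
Conditions: TESCl (2.5 equiv), imidazole, DMF, 0 °C to rt
Reagents that add atoms: chlorotriethylsilane, CC[Si](CC)(CC)Cl
Why: Exhaustive silylation of both hydroxyls is a standard protection and leaves the vinyl iodide untouched.

Step 8
Reactants: 12 1,5-bis(triethylsilyl) ether of diol 11
Product: 13 (2E,5R,6Z)-7-iodo-8-[(4-methoxybenzyl)oxy]-3-methyl-5-[(triethylsilyl)oxy]octa-2,6-dien-1-ol
Conditions: pyridinium p-toluenesulfonate (cat.), MeOH/CH2Cl2, −10 °C
Reagents that add atoms: none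
Why: Acid-catalysed methanolysis should cleave the unhindered primary allylic silyl ether much faster than the secondary one (selective desilylation).

Step 9
Reactants: 13 (2E,5R,6Z)-7-iodo-8-[(4-methoxybenzyl)oxy]-3-methyl-5-[(triethylsilyl)oxy]octa-2,6-dien-1-ol
Product: 14 methyl (2Z,4R,6E)-8-hydroxy-2-{[(4-methoxybenzyl)oxy]methyl}-6-methyl-4-[(triethylsilyl)oxy]octa-2,6-dienoate
Conditions: PdCl2(PPh3)2 (5 mol %), CO (1 atm), Et3N, MeOH/DMF, 50 °C
Reagents that add atoms: carbon monoxide, [C-]#[O+]; methanol, CO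
Why: Palladium-catalysed methoxycarbonylation of the vinyl iodide proceeds with retention, so the ester ends up cis to C8 (the silyl ether prevents butenolide formation).

Step 10
Reactants: 14 methyl (2Z,4R,6E)-8-hydroxy-2-{[(4-methoxybenzyl)oxy]methyl}-6-methyl-4-[(triethylsilyl)oxy]octa-2,6-dienoate
Product: 15 methyl (2Z,4R)-5-[(2R,3R)-3-(hydroxymethyl)-2-methyloxiran-2-yl]-2-{[(4-methoxybenzyl)oxy]methyl}-4-[(triethylsilyl)oxy]pent-2-enoate
Conditions: Ti(OiPr)4 (10 mol %), D-(−)-diethyl tartrate (12 mol %), tBuOOH, 4 Å molecular sieves, CH2Cl2, −20 °C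
Reagents that add atoms: tert-butyl hydroperoxide, CC(C)(C)OO
Why: Sharpless asymmetric epoxidation of the E-trisubstituted allylic alcohol with the D-tartrate should set C1 and C10 (both R, trans-oxirane) under reagent control, while the electron-poor enoate is inert.

Step 11
Reactants: 15 methyl (2Z,4R)-5-[(2R,3R)-3-(hydroxymethyl)-2-methyloxiran-2-yl]-2-{[(4-methoxybenzyl)oxy]methyl}-4-[(triethylsilyl)oxy]pent-2-enoate
Product: 16 methyl (2Z,4R)-5-[(2R,3S)-3-formyl-2-methyloxiran-2-yl]-2-{[(4-methoxybenzyl)oxy]methyl}-4-[(triethylsilyl)oxy]pent-2-enoate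
Conditions: Dess–Martin periodinane, NaHCO3, CH2Cl2, 0 °C
Reagents that add atoms: none
Why: Buffered Dess–Martin oxidation should give the epoxy aldehyde without epimerising the oxirane carbon (the descriptor changes only through the priority rules).

Step 12
Reactants: 16 methyl (2Z,4R)-5-[(2R,3S)-3-formyl-2-methyloxiran-2-yl]-2-{[(4-methoxybenzyl)oxy]methyl}-4-[(triethylsilyl)oxy]pent-2-enoate
Product: 17 methyl (2Z,4R)-5-[(2R,3R)-3-ethynyl-2-methyloxiran-2-yl]-2-{[(4-methoxybenzyl)oxy]methyl}-4-[(triethylsilyl)oxy]pent-2-enoate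
Conditions: dimethyl (1-diazo-2-oxopropyl)phosphonate, K2CO3, MeOH, 0 °C to rt
Reagents that add atoms: dimethyl (1-diazo-2-oxopropyl)phosphonate, COP(=O)(OC)C(=[N+]=[N-])C(C)=O
Why: Seyferth–Gilbert homologation with the Ohira–Bestmann reagent converts epoxy aldehydes into ethynyl oxiranes under mild carbonate conditions that the methyl ester and secondary silyl ether should tolerate.

Step 13
Reactants: 17 methyl (2Z,4R)-5-[(2R,3R)-3-ethynyl-2-methyloxiran-2-yl]-2-{[(4-methoxybenzyl)oxy]methyl}-4-[(triethylsilyl)oxy]pent-2-enoate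
Product: 18 methyl (2Z,4R)-5-[(2R,3R)-3-ethynyl-2-methyloxiran-2-yl]-2-(hydroxymethyl)-4-[(triethylsilyl)oxy]pent-2-enoate
Conditions: DDQ, CH2Cl2/pH 7 buffer, 0 °C
Reagents that add atoms: none
Why: Oxidative cleavage of the PMB ether by DDQ is orthogonal to the silyl ether, the oxirane and the alkyne, and is done before any oxidisable dienyl alcohol is present.

Step 14
Reactants: 1 but-2-yne-1,4-diol
Product: 19 4-[(tert-butyldiphenylsilyl)oxy]but-2-yn-1-ol
Conditions: TBDPSCl (1.0 equiv), imidazole, THF/DMF, 0 °C, diol in threefold excess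
Reagents that add atoms: tert-butylchlorodiphenylsilane, CC(C)(C)[Si](Cl)(c1ccccc1)c1ccccc1
Why: Statistical monosilylation of the symmetrical diol gives the mono-ether.

Step 15
Reactants: 19 4-[(tert-butyldiphenylsilyl)oxy]but-2-yn-1-ol
Product: 21 (2Z)-4-[(tert-butyldiphenylsilyl)oxy]-3-iodobut-2-en-1-ol, via cyclic alkenylalane 20 (not isolated)
Conditions: NaAlH2(OCH2CH2OMe)2 (Red-Al), THF, 0 °C; then I2, −78 to 0 °C
Reagents that add atoms: iodine, II
Why: The same hydroxyl-directed trans-hydroalumination/iodination should fix the C4=C5 geometry (C6 cis to iodine, the later C3 position).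

Step 16
Reactants: 18 methyl (2Z,4R)-5-[(2R,3R)-3-ethynyl-2-methyloxiran-2-yl]-2-(hydroxymethyl)-4-[(triethylsilyl)oxy]pent-2-enoate; 21 (2Z)-4-[(tert-butyldiphenylsilyl)oxy]-3-iodobut-2-en-1-ol
Product: 22 methyl (2Z,4R)-5-{(2R,3R)-3-[(3E)-3-{[(tert-butyldiphenylsilyl)oxy]methyl}-5-hydroxypent-3-en-1-yn-1-yl]-2-methyloxiran-2-yl}-2-(hydroxymethyl)-4-[(triethylsilyl)oxy]pent-2-enoate
Conditions: Pd(PPh3)4 (5 mol %), CuI (10 mol %), Et3N, THF, rt, degassed
Reagents that add atoms: none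
Why: Sonogashira coupling forms C3–C4 with retention of the vinyl iodide geometry, since oxidative addition of zerovalent palladium to the vinyl iodide at room temperature should outrun ionisation of the ethynyl oxirane.

Step 17
Reactants: 22 methyl (2Z,4R)-5-{(2R,3R)-3-[(3E)-3-{[(tert-butyldiphenylsilyl)oxy]methyl}-5-hydroxypent-3-en-1-yn-1-yl]-2-methyloxiran-2-yl}-2-(hydroxymethyl)-4-[(triethylsilyl)oxy]pent-2-enoate
Product: 23 methyl (2Z,4R)-5-{(2R,3R)-3-[(1Z,3E)-3-{[(tert-butyldiphenylsilyl)oxy]methyl}-5-hydroxypenta-1,3-dien-1-yl]-2-methyloxiran-2-yl}-2-(hydroxymethyl)-4-[(triethylsilyl)oxy]pent-2-enoate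
Conditions: H2 (1 atm), Pd/CaCO3 poisoned with Pb(OAc)2 (Lindlar catalyst), quinoline, EtOAc, 0 °C
Reagents that add atoms: none
Why: Lindlar semi-hydrogenation adds hydrogen syn to the conjugated alkyne and should give the Z C2=C3 bond, the trisubstituted enoate and the oxirane being far less reactive.

Step 18
Reactants: 23 methyl (2Z,4R)-5-{(2R,3R)-3-[(1Z,3E)-3-{[(tert-butyldiphenylsilyl)oxy]methyl}-5-hydroxypenta-1,3-dien-1-yl]-2-methyloxiran-2-yl}-2-(hydroxymethyl)-4-[(triethylsilyl)oxy]pent-2-enoate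
Product: 24 methyl (2Z,4R)-5-{(2R,3R)-3-[(1Z,3E)-3-{[(tert-butyldiphenylsilyl)oxy]methyl}-5-oxopenta-1,3-dien-1-yl]-2-methyloxiran-2-yl}-2-(hydroxymethyl)-4-[(triethylsilyl)oxy]pent-2-enoate
Conditions: MnO2 (activated, excess), CH2Cl2, 0 °C, short contact time
Reagents that add atoms: none
Why: Chemoselective MnO2 allylic oxidation: the electron-rich dienylic C6 carbinol should be oxidised much faster than the electron-poor C13 carbinol on the acrylate.

Step 19
Reactants: 24 methyl (2Z,4R)-5-{(2R,3R)-3-[(1Z,3E)-3-{[(tert-butyldiphenylsilyl)oxy]methyl}-5-oxopenta-1,3-dien-1-yl]-2-methyloxiran-2-yl}-2-(hydroxymethyl)-4-[(triethylsilyl)oxy]pent-2-enoate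
Product: 26 methyl (2E,4R)-2-(bromomethyl)-5-{(2R,3R)-3-[(1Z,3E)-3-{[(tert-butyldiphenylsilyl)oxy]methyl}-5-oxopenta-1,3-dien-1-yl]-2-methyloxiran-2-yl}-4-[(triethylsilyl)oxy]pent-2-enoate, via allylic mesylate 25 (not isolated)
Conditions: MsCl, iPr2NEt, CH2Cl2, −40 °C; then LiBr, THF, −40 to 0 °C; used at once
Reagents that add atoms: lithium bromide, [Li+].[Br-]
Why: Sulfonylation followed by direct SN2 displacement with bromide at low temperature (Finkelstein-type) should give the primary allylic bromide with the C7=C11 geometry intact.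

Step 20
Reactants: 26 methyl (2E,4R)-2-(bromomethyl)-5-{(2R,3R)-3-[(1Z,3E)-3-{[(tert-butyldiphenylsilyl)oxy]methyl}-5-oxopenta-1,3-dien-1-yl]-2-methyloxiran-2-yl}-4-[(triethylsilyl)oxy]pent-2-enoate
Product: 29 (1R,6R,7S,8R,10R,2Z,4E)-15-[(tert-butyldiphenylsilyl)oxy]-1,10-epoxy-8-[(triethylsilyl)oxy]germacra-2,4,11(13)-trien-12,6-olide, via allylchromium dichloride 27 (not isolated), via chromium alkoxide of the ring-closed hydroxy ester 28 (not isolated)
Conditions: CrCl2 (8 equiv), THF, 0 °C to rt, syringe-pump addition of 26 (final 2 mM); pH 7 buffer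
Reagents that add atoms: none
Why: Two equivalents of CrCl2 reduce the allylic bromide to the 2-(methoxycarbonyl)allylchromium 27 (trivalent chromium), which adds through its γ-carbon C7 to the C6 aldehyde in a closed six-membered chair transition state, and the chromium alkoxide 28 at O6 then acylates on the C12 methyl ester with loss of methoxide; the closest known reaction type is the chromium-mediated (Nozaki–Hiyama-type) intramolecular allylation of ω-formyl 2-(bromomethyl)acrylates, which is precedented for closing ten-membered carbocycles with concomitant α-methylene-γ-lactone formation. The ten-membered carbocycle closes in a 10-exo-trig mode at the aldehyde carbon (C6–C7 bond) and the γ-lactone in a 5-exo-trig mode (O6 onto C12). C6 is set relative to C7 by the chair: the C5 substituent of the aldehyde is equatorial and C8, which is trans to the CH2Cr carbon in this reagent, is also equatorial, giving the anti adduct and hence the trans-fused lactone. C7 is set relative to C8: allylic 1,3-strain with the cis ester puts H8 in the olefin plane, the tether carbon C9 must lie anti to the forming bond because the gauche alternative would place C5 and C9 in a syn-pentane relationship, and the silyl ether therefore sits on the side of the new bond, which corresponds to the spatial arrangement of the target at C6, C7 and C8 (C7 is labelled S in 29 only because the silyl ether changes the priorities). The step needs γ- over α-attack (secured by the closed transition state), 1,2-addition to the dienal (normal for allylchromium reagents), ring closure over oligomerisation (high dilution) and intact Z geometry at C2=C3 and C4=C5 (the dienal is made at or below 0 °C and used at once).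

Step 21
Reactants: 29 (1R,6R,7S,8R,10R,2Z,4E)-15-[(tert-butyldiphenylsilyl)oxy]-1,10-epoxy-8-[(triethylsilyl)oxy]germacra-2,4,11(13)-trien-12,6-olide
Product: 30 (1R,6R,7R,8R,10R,2Z,4E)-15-[(tert-butyldiphenylsilyl)oxy]-1,10-epoxy-8-hydroxygermacra-2,4,11(13)-trien-12,6-olide
Conditions: Et3N·3HF, THF/MeCN, rt
Reagents that add atoms: none
Why: Fluoride-mediated desilylation under nearly neutral conditions should remove the TES ether selectively in the presence of the TBDPS ether, the dienyl oxirane and the α-methylene lactone.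

Step 22
Reactants: 31 4-methylfuran-2(5H)-one
Product: 34 4-methoxybenzyl (2Z)-4-acetoxy-3-methylbut-2-enoate, via sodium (2Z)-4-hydroxy-3-methylbut-2-enoate 32 (not isolated), via 4-methoxybenzyl (2Z)-4-hydroxy-3-methylbut-2-enoate 33 (not isolated)
Conditions: NaOH (1.0 equiv), H2O/THF, 0 °C, evaporate; 4-methoxybenzyl chloride, Bu4NI (cat.), DMF, rt; then Ac2O, pyridine, DMAP (cat.), 0 °C
Reagents that add atoms: sodium hydroxide, [Na+].[OH-]; 4-methoxybenzyl chloride, COc1ccc(CCl)cc1; acetic anhydride, CC(=O)OC(C)=O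
Why: Saponification of the butenolide keeps the Z geometry imposed by the ring, O-alkylation of the carboxylate does not activate the acyl group (so relactonisation is avoided), and acetylation then blocks the hydroxyl.

Step 23
Reactants: 34 4-methoxybenzyl (2Z)-4-acetoxy-3-methylbut-2-enoate
Product: 35 (2Z)-4-acetoxy-3-methylbut-2-enoic acid
Conditions: CF3CO2H, anisole, CH2Cl2, 0 °C
Reagents that add atoms: none
Why: Acidolysis of the PMB ester with anisole as cation scavenger should free the acid without touching the acetate or the double-bond geometry.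

Step 24
Reactants: 30 (1R,6R,7R,8R,10R,2Z,4E)-15-[(tert-butyldiphenylsilyl)oxy]-1,10-epoxy-8-hydroxygermacra-2,4,11(13)-trien-12,6-olide; 35 (2Z)-4-acetoxy-3-methylbut-2-enoic acid
Product: 36 (1R,6R,7R,8R,10R,2Z,4E)-8-{[(2Z)-4-acetoxy-3-methylbut-2-enoyl]oxy}-15-[(tert-butyldiphenylsilyl)oxy]-1,10-epoxygermacra-2,4,11(13)-trien-12,6-olide
Conditions: iPrN=C=NiPr, DMAP (cat.), CH2Cl2, 0 °C to rt
Reagents that add atoms: none
Why: Steglich esterification acylates the secondary C8 hydroxyl with retention at C8 under neutral conditions.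

Step 25
Reactants: 36 (1R,6R,7R,8R,10R,2Z,4E)-8-{[(2Z)-4-acetoxy-3-methylbut-2-enoyl]oxy}-15-[(tert-butyldiphenylsilyl)oxy]-1,10-epoxygermacra-2,4,11(13)-trien-12,6-olide
Product: 37 CNP0292814.1, (1R,6R,7R,8R,10R,2Z,4E)-8-{[(2Z)-4-acetoxy-3-methylbut-2-enoyl]oxy}-1,10-epoxy-15-hydroxygermacra-2,4,11(13)-trien-12,6-olide
Conditions: Bu4NF/AcOH (1:1), THF, 0 °C to rt
Reagents that add atoms: none
Why: Acetic acid-buffered fluoride desilylation should cleave the primary allylic TBDPS ether while sparing the acetate, the α-methylene lactone and the dienyl oxirane.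

**Compound list**
1 | but-2-yne-1,4-diol | OCC#CCO | starting material
2 | 4-[(4-methoxybenzyl)oxy]but-2-yn-1-ol | OCC#CCOCc1ccc(OC)cc1 | intermediate
3 | 4-[(4-methoxybenzyl)oxy]but-2-ynal | O=CC#CCOCc1ccc(OC)cc1 | intermediate
4 | methyl 3-methylbut-2-enoate | COC(=O)C=C(C)C | starting material
5 | lithium 1-methoxy-3-methylbuta-1,3-dien-1-olate (not isolated) | [Li+].[O-]C(OC)=CC(C)=C | intermediate
6 | tert-butyl{[(1Z)-1-methoxy-3-methylbuta-1,3-dien-1-yl]oxy}dimethylsilane | COC(/O[Si](C)(C)C(C)(C)C)=C/C(C)=C | intermediate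
7 | methyl (2E,5R)-8-[(4-methoxybenzyl)oxy]-3-methyl-5-[(trichlorosilyl)oxy]oct-2-en-6-ynoate (not isolated) | COC(=O)/C=C(\C)C[C@@H](O[Si](Cl)(Cl)Cl)C#CCOCc1ccc(OC)cc1 | intermediate
8 | methyl (2E,5R)-5-hydroxy-8-[(4-methoxybenzyl)oxy]-3-methyloct-2-en-6-ynoate | COC(=O)/C=C(\C)C[C@@H](O)C#CCOCc1ccc(OC)cc1 | intermediate
9 | (2E,5R)-8-[(4-methoxybenzyl)oxy]-3-methyloct-2-en-6-yne-1,5-diol | OC/C=C(\C)C[C@@H](O)C#CCOCc1ccc(OC)cc1 | intermediate
10 | cyclic alkenylalane (1,2-oxaluminole, Al on C11) from 9, drawn in simplified neutral form (not isolated) | COCCO[Al]1O[C@H](C/C(C)=C/CO)C=C1COCc2ccc(OC)cc2 | intermediate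
11 | (2E,5R,6Z)-7-iodo-8-[(4-methoxybenzyl)oxy]-3-methylocta-2,6-diene-1,5-diol | OC/C=C(\C)C[C@@H](O)/C=C(\I)COCc1ccc(OC)cc1 | intermediate
12 | 1,5-bis(triethylsilyl) ether of diol 11 | CC[Si](CC)(CC)OC/C=C(\C)C[C@@H](O[Si](CC)(CC)CC)/C=C(\I)COCc1ccc(OC)cc1 | intermediate
13 | (2E,5R,6Z)-7-iodo-8-[(4-methoxybenzyl)oxy]-3-methyl-5-[(triethylsilyl)oxy]octa-2,6-dien-1-ol | OC/C=C(\C)C[C@@H](O[Si](CC)(CC)CC)/C=C(\I)COCc1ccc(OC)cc1 | intermediate
14 | methyl (2Z,4R,6E)-8-hydroxy-2-{[(4-methoxybenzyl)oxy]methyl}-6-methyl-4-[(triethylsilyl)oxy]octa-2,6-dienoate | OC/C=C(\C)C[C@@H](O[Si](CC)(CC)CC)/C=C(/COCc1ccc(OC)cc1)C(=O)OC | intermediate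
15 | methyl (2Z,4R)-5-[(2R,3R)-3-(hydroxymethyl)-2-methyloxiran-2-yl]-2-{[(4-methoxybenzyl)oxy]methyl}-4-[(triethylsilyl)oxy]pent-2-enoate | OC[C@H]1O[C@]1(C)C[C@@H](O[Si](CC)(CC)CC)/C=C(/COCc2ccc(OC)cc2)C(=O)OC | intermediate
16 | methyl (2Z,4R)-5-[(2R,3S)-3-formyl-2-methyloxiran-2-yl]-2-{[(4-methoxybenzyl)oxy]methyl}-4-[(triethylsilyl)oxy]pent-2-enoate | O=C[C@H]1O[C@]1(C)C[C@@H](O[Si](CC)(CC)CC)/C=C(/COCc2ccc(OC)cc2)C(=O)OC | intermediate
17 | methyl (2Z,4R)-5-[(2R,3R)-3-ethynyl-2-methyloxiran-2-yl]-2-{[(4-methoxybenzyl)oxy]methyl}-4-[(triethylsilyl)oxy]pent-2-enoate | C#C[C@H]1O[C@]1(C)C[C@@H](O[Si](CC)(CC)CC)/C=C(/COCc2ccc(OC)cc2)C(=O)OC | intermediate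
18 | methyl (2Z,4R)-5-[(2R,3R)-3-ethynyl-2-methyloxiran-2-yl]-2-(hydroxymethyl)-4-[(triethylsilyl)oxy]pent-2-enoate | C#C[C@H]1O[C@]1(C)C[C@@H](O[Si](CC)(CC)CC)/C=C(/CO)C(=O)OC | intermediate
19 | 4-[(tert-butyldiphenylsilyl)oxy]but-2-yn-1-ol | OCC#CCO[Si](c1ccccc1)(c1ccccc1)C(C)(C)C | intermediate
20 | cyclic alkenylalane (1,2-oxaluminole) from 19, drawn in simplified neutral form (not isolated) | COCCO[Al]1OCC=C1CO[Si](c2ccccc2)(c2ccccc2)C(C)(C)C | intermediate
21 | (2Z)-4-[(tert-butyldiphenylsilyl)oxy]-3-iodobut-2-en-1-ol | OC/C=C(\I)CO[Si](c1ccccc1)(c1ccccc1)C(C)(C)C | intermediate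
22 | methyl (2Z,4R)-5-{(2R,3R)-3-[(3E)-3-{[(tert-butyldiphenylsilyl)oxy]methyl}-5-hydroxypent-3-en-1-yn-1-yl]-2-methyloxiran-2-yl}-2-(hydroxymethyl)-4-[(triethylsilyl)oxy]pent-2-enoate | OC/C=C(CO[Si](c1ccccc1)(c1ccccc1)C(C)(C)C)\C#C[C@H]2O[C@]2(C)C[C@@H](O[Si](CC)(CC)CC)/C=C(/CO)C(=O)OC | intermediate
23 | methyl (2Z,4R)-5-{(2R,3R)-3-[(1Z,3E)-3-{[(tert-butyldiphenylsilyl)oxy]methyl}-5-hydroxypenta-1,3-dien-1-yl]-2-methyloxiran-2-yl}-2-(hydroxymethyl)-4-[(triethylsilyl)oxy]pent-2-enoate | OC/C=C(CO[Si](c1ccccc1)(c1ccccc1)C(C)(C)C)\C=C/[C@H]2O[C@]2(C)C[C@@H](O[Si](CC)(CC)CC)/C=C(/CO)C(=O)OC | intermediate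
24 | methyl (2Z,4R)-5-{(2R,3R)-3-[(1Z,3E)-3-{[(tert-butyldiphenylsilyl)oxy]methyl}-5-oxopenta-1,3-dien-1-yl]-2-methyloxiran-2-yl}-2-(hydroxymethyl)-4-[(triethylsilyl)oxy]pent-2-enoate | O=C/C=C(CO[Si](c1ccccc1)(c1ccccc1)C(C)(C)C)\C=C/[C@H]2O[C@]2(C)C[C@@H](O[Si](CC)(CC)CC)/C=C(/CO)C(=O)OC | intermediate
25 | methanesulfonate of the C13 hydroxyl of 24 (not isolated) | O=C/C=C(CO[Si](c1ccccc1)(c1ccccc1)C(C)(C)C)\C=C/[C@H]2O[C@]2(C)C[C@@H](O[Si](CC)(CC)CC)/C=C(/COS(C)(=O)=O)C(=O)OC | intermediate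
26 | methyl (2E,4R)-2-(bromomethyl)-5-{(2R,3R)-3-[(1Z,3E)-3-{[(tert-butyldiphenylsilyl)oxy]methyl}-5-oxopenta-1,3-dien-1-yl]-2-methyloxiran-2-yl}-4-[(triethylsilyl)oxy]pent-2-enoate | O=C/C=C(CO[Si](c1ccccc1)(c1ccccc1)C(C)(C)C)\C=C/[C@H]2O[C@]2(C)C[C@@H](O[Si](CC)(CC)CC)/C=C(/CBr)C(=O)OC | intermediate
27 | allylchromium dichloride from 26 (Cr on C13, trivalent chromium, not isolated) | O=C/C=C(CO[Si](c1ccccc1)(c1ccccc1)C(C)(C)C)\C=C/[C@H]2O[C@]2(C)C[C@@H](O[Si](CC)(CC)CC)/C=C(/C[Cr](Cl)Cl)C(=O)OC | intermediate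
28 | dichlorochromium alkoxide (at O6) of the ring-closed ten-membered hydroxy ester, C6–C7 bond formed, methyl ester not yet lactonised (not isolated) | C=C(C(=O)OC)[C@H]1[C@H](O[Cr](Cl)Cl)/C=C(CO[Si](c2ccccc2)(c2ccccc2)C(C)(C)C)\C=C/[C@H]3O[C@]3(C)C[C@H]1O[Si](CC)(CC)CC | intermediate
29 | (1R,6R,7S,8R,10R,2Z,4E)-15-[(tert-butyldiphenylsilyl)oxy]-1,10-epoxy-8-[(triethylsilyl)oxy]germacra-2,4,11(13)-trien-12,6-olide | C=C1C(=O)O[C@@H]2/C=C(CO[Si](c4ccccc4)(c4ccccc4)C(C)(C)C)\C=C/[C@H]3O[C@]3(C)C[C@@H](O[Si](CC)(CC)CC)[C@@H]12 | intermediate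
30 | (1R,6R,7R,8R,10R,2Z,4E)-15-[(tert-butyldiphenylsilyl)oxy]-1,10-epoxy-8-hydroxygermacra-2,4,11(13)-trien-12,6-olide | C=C1C(=O)O[C@@H]2/C=C(CO[Si](c4ccccc4)(c4ccccc4)C(C)(C)C)\C=C/[C@H]3O[C@]3(C)C[C@@H](O)[C@@H]12 | intermediate
31 | 4-methylfuran-2(5H)-one | CC1=CC(=O)OC1 | starting material
32 | sodium (2Z)-4-hydroxy-3-methylbut-2-enoate (not isolated) | C/C(CO)=C/C(=O)[O-].[Na+] | intermediate
33 | 4-methoxybenzyl (2Z)-4-hydroxy-3-methylbut-2-enoate (not isolated) | C/C(CO)=C/C(=O)OCc1ccc(OC)cc1 | intermediate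
34 | 4-methoxybenzyl (2Z)-4-acetoxy-3-methylbut-2-enoate | C/C(COC(C)=O)=C/C(=O)OCc1ccc(OC)cc1 | intermediate
35 | (2Z)-4-acetoxy-3-methylbut-2-enoic acid | C/C(COC(C)=O)=C/C(=O)O | intermediate
36 | (1R,6R,7R,8R,10R,2Z,4E)-8-{[(2Z)-4-acetoxy-3-methylbut-2-enoyl]oxy}-15-[(tert-butyldiphenylsilyl)oxy]-1,10-epoxygermacra-2,4,11(13)-trien-12,6-olide | C=C1C(=O)O[C@@H]2/C=C(CO[Si](c4ccccc4)(c4ccccc4)C(C)(C)C)\C=C/[C@H]3O[C@]3(C)C[C@@H](OC(=O)/C=C(/C)COC(C)=O)[C@@H]12 | intermediate
37 | CNP0292814.1, (1R,6R,7R,8R,10R,2Z,4E)-8-{[(2Z)-4-acetoxy-3-methylbut-2-enoyl]oxy}-1,10-epoxy-15-hydroxygermacra-2,4,11(13)-trien-12,6-olide | C=C1C(=O)O[C@@H]2/C=C(CO)\C=C/[C@H]3O[C@]3(C)C[C@@H](OC(=O)/C=C(/C)COC(C)=O)[C@@H]12 | target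

**Step count and risks**

Total step count: 25. Longest linear sequence: 20 (steps 1, 2, 4–13, 16–21, 24, 25).

Steps most likely to fail:

1. Step 20. The ring closure is slow at high dilution, which gives time for three competing processes: loss of the bromide-derived geometry of the allylchromium by 1,3-metal shift (this opens the chair with C8 axial and leads to the 6,7-cis lactone), thermal Z-to-E isomerisation of the cis,cis-dienal through reversible oxa-6π electrocyclisation, and intermolecular allylation. The fallback closes the ring one stage earlier, on the enyne, and introduces the Z C2=C3 bond last inside the ring. It sets out from 22: MnO2 oxidation of the dienylic carbinol should give the hydroxy enynal F1, which cannot electrocyclise. Mesylation (MsCl, iPr2NEt) and LiBr displacement should give the enynal bromide F2. CrCl2 under the same high-dilution conditions should close the ten-membered enyne lactone F3. Lindlar semi-hydrogenation of the ring alkyne should then give the Z alkene, and the route is rejoined at 29.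

2. Step 18. The heterogeneous oxidation may over-oxidise the C13 carbinol, and the cis,cis-dienal may isomerise during the oxidation and the sulfonylation that follows. The fallback replaces chemoselective oxidation by protecting-group differentiation. It sets out from 21 and 18: silylation of 21 (TESCl, imidazole) should give the bis-silyl vinyl iodide F4. Sonogashira coupling of F4 with 18 should give the enyne F5, and Lindlar reduction the diene F6, whose only free hydroxyl is at C13. Appel bromination (CBr4, PPh3) should give the bromide F7. A Swern oxidation (oxalyl chloride, DMSO, then iPr2NEt), which is known to convert primary triethylsilyl ethers directly into aldehydes while sparing secondary ones, should then deliver 26, where the route is rejoined with the dienal formed immediately before the key step.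

3. Step 4. Enantio- and γ-selectivity may be insufficient in the catalytic aldol addition to a small linear ynal. The fallback sets C8 by reduction instead. It sets out from 3 and 6: a BF3·OEt2-promoted vinylogous Mukaiyama aldol should give the racemic hydroxy ester F8. Dess–Martin oxidation should give the ynone F9. Noyori asymmetric transfer hydrogenation with RuCl[(R,R)-TsDPEN](p-cymene) in isopropanol (the catalyst enantiomer expected to give the 5R carbinol; ynones are privileged substrates) should return 8, where the route is rejoined.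

Further compounds
F1 | step 20 | methyl (2Z,4R)-5-{(2R,3R)-3-[(3E)-3-{[(tert-butyldiphenylsilyl)oxy]methyl}-5-oxopent-3-en-1-yn-1-yl]-2-methyloxiran-2-yl}-2-(hydroxymethyl)-4-[(triethylsilyl)oxy]pent-2-enoate | O=C/C=C(CO[Si](c1ccccc1)(c1ccccc1)C(C)(C)C)\C#C[C@H]2O[C@]2(C)C[C@@H](O[Si](CC)(CC)CC)/C=C(/CO)C(=O)OC
F2 | step 20 | methyl (2E,4R)-2-(bromomethyl)-5-{(2R,3R)-3-[(3E)-3-{[(tert-butyldiphenylsilyl)oxy]methyl}-5-oxopent-3-en-1-yn-1-yl]-2-methyloxiran-2-yl}-4-[(triethylsilyl)oxy]pent-2-enoate | O=C/C=C(CO[Si](c1ccccc1)(c1ccccc1)C(C)(C)C)\C#C[C@H]2O[C@]2(C)C[C@@H](O[Si](CC)(CC)CC)/C=C(/CBr)C(=O)OC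
F3 | step 20 | (1R,6R,7S,8R,10R,4E)-15-[(tert-butyldiphenylsilyl)oxy]-1,10-epoxy-8-[(triethylsilyl)oxy]germacra-4,11(13)-dien-2-yn-12,6-olide | C=C1C(=O)O[C@@H]2/C=C(CO[Si](c4ccccc4)(c4ccccc4)C(C)(C)C)\C#C[C@H]3O[C@]3(C)C[C@@H](O[Si](CC)(CC)CC)[C@@H]12
F4 | step 18 | triethyl{[(2Z)-4-[(tert-butyldiphenylsilyl)oxy]-3-iodobut-2-en-1-yl]oxy}silane | CC[Si](CC)(CC)OC/C=C(\I)CO[Si](c1ccccc1)(c1ccccc1)C(C)(C)C
F5 | step 18 | methyl (2Z,4R)-5-{(2R,3R)-3-[(3E)-3-{[(tert-butyldiphenylsilyl)oxy]methyl}-5-[(triethylsilyl)oxy]pent-3-en-1-yn-1-yl]-2-methyloxiran-2-yl}-2-(hydroxymethyl)-4-[(triethylsilyl)oxy]pent-2-enoate | CC[Si](CC)(CC)OC/C=C(CO[Si](c1ccccc1)(c1ccccc1)C(C)(C)C)\C#C[C@H]2O[C@]2(C)C[C@@H](O[Si](CC)(CC)CC)/C=C(/CO)C(=O)OC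
F6 | step 18 | methyl (2Z,4R)-5-{(2R,3R)-3-[(1Z,3E)-3-{[(tert-butyldiphenylsilyl)oxy]methyl}-5-[(triethylsilyl)oxy]penta-1,3-dien-1-yl]-2-methyloxiran-2-yl}-2-(hydroxymethyl)-4-[(triethylsilyl)oxy]pent-2-enoate | CC[Si](CC)(CC)OC/C=C(CO[Si](c1ccccc1)(c1ccccc1)C(C)(C)C)\C=C/[C@H]2O[C@]2(C)C[C@@H](O[Si](CC)(CC)CC)/C=C(/CO)C(=O)OC
F7 | step 18 | methyl (2E,4R)-2-(bromomethyl)-5-{(2R,3R)-3-[(1Z,3E)-3-{[(tert-butyldiphenylsilyl)oxy]methyl}-5-[(triethylsilyl)oxy]penta-1,3-dien-1-yl]-2-methyloxiran-2-yl}-4-[(triethylsilyl)oxy]pent-2-enoate | CC[Si](CC)(CC)OC/C=C(CO[Si](c1ccccc1)(c1ccccc1)C(C)(C)C)\C=C/[C@H]2O[C@]2(C)C[C@@H](O[Si](CC)(CC)CC)/C=C(/CBr)C(=O)OC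
F8 | step 4 | methyl (2E)-5-hydroxy-8-[(4-methoxybenzyl)oxy]-3-methyloct-2-en-6-ynoate, racemic at C5 | COC(=O)/C=C(\C)CC(O)C#CCOCc1ccc(OC)cc1
F9 | step 4 | methyl (2E)-8-[(4-methoxybenzyl)oxy]-3-methyl-5-oxooct-2-en-6-ynoate | COC(=O)/C=C(\C)CC(=O)C#CCOCc1ccc(OC)cc1
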